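## Retrosynthetic overview

1. The target is three acylphloroglucinol rings, A–CH2–B–CH2–C: ring A is an aspidinol unit, ring B phloroacetophenone, ring C a 4,6-dihydroxy-2-methoxy-3-methylbutyrophenone unit. The last bond made joins the CH2 on ring C to the one unsubstituted carbon of ring B in dimer 7.
2. Enabling feature: the ring C carbon that carries this CH2 lies between two free phenolic OH groups, so a CH2–NMe2 placed there is an o-hydroxybenzylamine that collapses to an o-quinone methide. Ring B of 7 keeps a single C–H, flanked by two OH and para to the third (the carbon of a vinylogous acid).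
3. The key step is run as a three-component union (monomer 10 + CH2(NMe2)2 + dimer 7). Both C–C bonds of the second bridge form in one flask, on unprotected phenols, as the last step.
4. Dimer 7 comes from the same kind of union of aspidinol 3 with excess phloroacetophenone 4. Rings A and C both come from ketone 2 (butyrylation of 1) by complementary O-methylation: the para-OH directly, the hindered ortho-OH after bis-MOM protection.
5. No ring is built: the benzene rings are bought (1 for rings A and C, 4 for ring B) and joined in the order A–B, then AB–C.

Key step: step 7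

Remark: the target has no stereocentre and no stereogenic double bond, so no configuration has to be set; 2-methylphloroglucinol (1) and phloroacetophenone (4) are taken as purchased.

## Route

Step 1
Reactants: 1 2-methylbenzene-1,3,5-triol (2-methylphloroglucinol)
Product: 2 1-(2,4,6-trihydroxy-3-methylphenyl)butan-1-one
Conditions: PrCOCl (1.1 equiv), AlCl3 (3.5 equiv), PhNO2–CH2Cl2, 0 → 60 °C; ice/HCl
Reagents that add atoms: butanoyl chloride, CCCC(=O)Cl
Why: Friedel–Crafts acylation of a phloroglucinol; the two free nuclear carbons of 1 are equivalent, so only one mono-ketone can form, and the first acyl group deactivates the ring towards a second acylation.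

Step 2
Reactants: 2 1-(2,4,6-trihydroxy-3-methylphenyl)butan-1-one
Product: 3 1-(2,6-dihydroxy-4-methoxy-3-methylphenyl)butan-1-one (aspidinol)
Conditions: Me2SO4 (1.0 equiv), K2CO3 (1.0 equiv), acetone, 0 °C → rt
Reagents that add atoms: dimethyl sulfate, COS(=O)(=O)OC
Why: Partial Williamson O-methylation; the 4-OH para to the ketone is the most acidic phenol and is not shielded by the acyl group, so one equivalent of a hard methylating agent should etherify it and leave the two ortho-OH groups free.

Step 3
Reactants: 3 1-(2,6-dihydroxy-4-methoxy-3-methylphenyl)butan-1-one (aspidinol); 4 1-(2,4,6-trihydroxyphenyl)ethan-1-one (phloroacetophenone)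
Product: 7 1-{3-[(3-acetyl-2,4,6-trihydroxyphenyl)methyl]-2,6-dihydroxy-4-methoxy-5-methylphenyl}butan-1-one, via Mannich base 5 (not isolated), via o-quinone methide 6 (not isolated)
Conditions: CH2(NMe2)2 (1.0 equiv), 1,4-dioxane, 0 °C → rt; then 4 (3 equiv), 80 °C, N2 sweep; 1 M HCl work-up
Reagents that add atoms: N,N,N′,N′-tetramethylmethanediamine [bis(dimethylamino)methane], CN(C)CN(C)C
Why: Phenolic Mannich reaction at the only unsubstituted carbon of 3 gives 5, which on heating loses dimethylamine to the o-quinone methide 6 that is trapped at carbon (conjugate addition/Friedel–Crafts benzylation, then rearomatisation) by 4, whose two free positions are equivalent and whose threefold excess should suppress a second benzylation.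

Step 4
Reactants: 2 1-(2,4,6-trihydroxy-3-methylphenyl)butan-1-one
Product: 8 1-[2-hydroxy-4,6-bis(methoxymethoxy)-3-methylphenyl]butan-1-one
Conditions: MOMCl (2.1 equiv), iPr2NEt (2.5 equiv), CH2Cl2, 0 °C → rt
Reagents that add atoms: chloromethyl methyl ether, COCCl
Why: Acetal (MOM ether) protection under kinetic control; the para 4-OH and the less hindered ortho 6-OH should react, while the 2-OH wedged between the butanoyl and methyl groups stays as the chelated, least accessible phenol.

Step 5
Reactants: 8 1-[2-hydroxy-4,6-bis(methoxymethoxy)-3-methylphenyl]butan-1-one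
Product: 9 1-[2-methoxy-4,6-bis(methoxymethoxy)-3-methylphenyl]butan-1-one
Conditions: MeI (3 equiv), K2CO3 (3 equiv), DMF, 50 °C
Reagents that add atoms: iodomethane, CI
Why: Williamson methylation of the one remaining (chelated, hindered) phenol with excess reagent in a dipolar solvent; the MOM ethers are stable to base and carbonate is too weak to enolise the ketone.

Step 6
Reactants: 9 1-[2-methoxy-4,6-bis(methoxymethoxy)-3-methylphenyl]butan-1-one
Product: 10 1-(4,6-dihydroxy-2-methoxy-3-methylphenyl)butan-1-one
Conditions: 3 M HCl, MeOH, 50 °C
Reagents that add atoms: none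
Why: Acid-catalysed acetal exchange with methanol removes both MOM groups as dimethoxymethane, while the aryl methyl ether and the ketone are untouched and the large excess of methanol keeps the released formaldehyde unit from alkylating the ring.

Step 7
Reactants: 10 1-(4,6-dihydroxy-2-methoxy-3-methylphenyl)butan-1-one; 7 1-{3-[(3-acetyl-2,4,6-trihydroxyphenyl)methyl]-2,6-dihydroxy-4-methoxy-5-methylphenyl}butan-1-one
Product: 13 1-[3-({3-acetyl-5-[(3-butanoyl-2,4-dihydroxy-6-methoxy-5-methylphenyl)methyl]-2,4,6-trihydroxyphenyl}methyl)-2,4-dihydroxy-6-methoxy-5-methylphenyl]butan-1-one (target CNP0184345.0), via Mannich base 11 (not isolated), via o-quinone methide 12 (not isolated)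
Conditions: CH2(NMe2)2 (1.0 equiv), 1,4-dioxane, 0 °C → rt; then 7 (1.0 equiv), 80 °C, N2 sweep; 1 M HCl work-up
Reagents that add atoms: N,N,N′,N′-tetramethylmethanediamine [bis(dimethylamino)methane], CN(C)CN(C)C
Why: The acidic phenol 10 opens the aminal to CH2=NMe2+ and is aminomethylated (phenolic Mannich reaction) at its only free carbon to give 11; on heating, the zwitterion of 11 expels dimethylamine in a 1,4-elimination to the o-quinone methide 12, the single unsubstituted carbon of ring B in 7 adds to its exocyclic CH2 (conjugate addition/Friedel–Crafts benzylation), and tautomerisation of the resulting dienone restores the arene and fixes the CH2–C(ring B) bond. The closest known reaction type is the thermal C-benzylation of phloroglucinols and other enols by ortho-hydroxybenzyl Mannich bases, including its one-flask three-component form used for methylene-bridged acylphloroglucinol hetero-dimers. No ring is closed and no stereocentre is created. The step needs C- over O-benzylation and cross- over homo-coupling: 7 offers one nuclear C–H and its O-adducts (aryl benzyl ethers) revert to 12, whereas 10 is converted completely into 11 at or below room temperature before 7 is added, so no species with a free nuclear carbon other than 7 meets 12. A moderate temperature for the elimination and a nitrogen sweep that removes dimethylamine should limit amine-mediated exchange of the bridge already present in 7.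

## Compound list

1 | 2-methylbenzene-1,3,5-triol (2-methylphloroglucinol) | Cc1c(O)cc(O)cc1O | starting material
2 | 1-(2,4,6-trihydroxy-3-methylphenyl)butan-1-one | CCCC(=O)c1c(O)cc(O)c(C)c1O | intermediate
3 | 1-(2,6-dihydroxy-4-methoxy-3-methylphenyl)butan-1-one (aspidinol) | CCCC(=O)c1c(O)c(C)c(OC)cc1O | intermediate
4 | 1-(2,4,6-trihydroxyphenyl)ethan-1-one (phloroacetophenone) | CC(=O)c1c(O)cc(O)cc1O | starting material
5 | 1-{3-[(dimethylamino)methyl]-2,6-dihydroxy-4-methoxy-5-methylphenyl}butan-1-one | CCCC(=O)c1c(O)c(C)c(OC)c(CN(C)C)c1O | intermediate (not isolated)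
6 | 2-butanoyl-3-hydroxy-5-methoxy-4-methyl-6-methylidenecyclohexa-2,4-dien-1-one | C=C1C(=O)C(C(=O)CCC)=C(O)C(C)=C1OC | intermediate (not isolated)
7 | 1-{3-[(3-acetyl-2,4,6-trihydroxyphenyl)methyl]-2,6-dihydroxy-4-methoxy-5-methylphenyl}butan-1-one | CCCC(=O)c1c(O)c(C)c(OC)c(Cc2c(O)cc(O)c(C(C)=O)c2O)c1O | intermediate
8 | 1-[2-hydroxy-4,6-bis(methoxymethoxy)-3-methylphenyl]butan-1-one | CCCC(=O)c1c(O)c(C)c(OCOC)cc1OCOC | intermediate
9 | 1-[2-methoxy-4,6-bis(methoxymethoxy)-3-methylphenyl]butan-1-one | CCCC(=O)c1c(OC)c(C)c(OCOC)cc1OCOC | intermediate
10 | 1-(4,6-dihydroxy-2-methoxy-3-methylphenyl)butan-1-one | CCCC(=O)c1c(OC)c(C)c(O)cc1O | intermediate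
11 | 1-{3-[(dimethylamino)methyl]-2,4-dihydroxy-6-methoxy-5-methylphenyl}butan-1-one | CCCC(=O)c1c(OC)c(C)c(O)c(CN(C)C)c1O | intermediate (not isolated)
12 | 4-butanoyl-5-hydroxy-3-methoxy-2-methyl-6-methylidenecyclohexa-2,4-dien-1-one | C=C1C(=O)C(C)=C(OC)C(C(=O)CCC)=C1O | intermediate (not isolated)
13 | 1-[3-({3-acetyl-5-[(3-butanoyl-2,4-dihydroxy-6-methoxy-5-methylphenyl)methyl]-2,4,6-trihydroxyphenyl}methyl)-2,4-dihydroxy-6-methoxy-5-methylphenyl]butan-1-one | CCCC(=O)c1c(O)c(C)c(OC)c(Cc2c(O)c(Cc3c(O)c(C)c(OC)c(C(=O)CCC)c3O)c(O)c(C(C)=O)c2O)c1O | target

## Step count and risks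

Total step count: 7. Longest linear sequence: 5 steps (steps 1, 4, 5, 6, 7, from 1 to 13).

Steps most likely to fail:

Step 7. The methylene bridges may exchange under heat and liberated amine: retro-Michael fragmentation of the bridge in 7 or in the product, followed by recombination, would scramble the three rings, and any unconsumed aminomethylating agent would lead to homo-coupling. The fallback is an amine-free, acid-mediated union through a boron-templated temporary ring. It sets out from 10: ortho-specific hydroxymethylation with paraformaldehyde and phenylboronic acid (cat. propionic acid, toluene, reflux with water separation) should give the cyclic boronate 1-(5-hydroxy-7-methoxy-8-methyl-2-phenyl-4H-1,3,2-benzodioxaborinin-6-yl)butan-1-one F1 (drawn closed onto O-4; the isomer closed onto O-6 would serve equally). A Brønsted acid (cat. TFA in CH2Cl2, or propionic acid in toluene at 60–80 °C) then opens F1 to the same quinone methide or its boron-bound benzylic cation, which benzylates the free carbon of ring B in 7; aqueous work-up removes phenylboronic acid. The fallback comes back to the route at 13.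

Step 4. The second MOM group may go onto the wrong ortho-phenol (O-2 instead of O-6) or a third may be introduced, which would carry a regioisomeric ring C through the route. The fallback replaces selective protection by exhaustive protection and chelation-assisted selective deprotection. It sets out from 2: MOMCl (4 equiv), NaH (3.3 equiv), DMF, 0 °C should give 1-[2,4,6-tris(methoxymethoxy)-3-methylphenyl]butan-1-one F2. Brief treatment with cat. I2 in MeOH at rt (or 0.1 M HCl–MeOH at 0 °C) should then cleave only the ortho MOM group compressed between the butanoyl and methyl groups, the most strained acetal, whose loss is assisted by hydrogen bonding of the new phenol to the ketone. The fallback comes back to the route at 8.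

Step 3. Ring B may be benzylated twice, and the bridge may exchange, so that the dimer is accompanied by the bis-adduct. The fallback reverses the polarity of the union. It sets out from 4: CH2(NMe2)2 (1.0 equiv), dioxane, 0 °C should give the mono-Mannich base 1-{3-[(dimethylamino)methyl]-2,4,6-trihydroxyphenyl}ethan-1-one F3, which separates as a zwitterion and so resists a second aminomethylation. F3 is isolated and added slowly to aspidinol 3 (2 equiv) in dioxane at 80 °C; the single free carbon of 3 can accept only one benzyl group, and the excess of 3 outcompetes self-condensation of the ring B quinone methide. The fallback comes back to the route at 7.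

Further compounds
F1 | step 7 | 1-(5-hydroxy-7-methoxy-8-methyl-2-phenyl-4H-1,3,2-benzodioxaborinin-6-yl)butan-1-one | CCCC(=O)c1c(OC)c(C)c2OB(c3ccccc3)OCc2c1O
F2 | step 4 | 1-[2,4,6-tris(methoxymethoxy)-3-methylphenyl]butan-1-one | CCCC(=O)c1c(OCOC)c(C)c(OCOC)cc1OCOC
F3 | step 3 | 1-{3-[(dimethylamino)methyl]-2,4,6-trihydroxyphenyl}ethan-1-one | CC(=O)c1c(O)cc(O)c(CN(C)C)c1O
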